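The route rests on disconnecting both carbon–carbon bonds of the exocyclic carbinol carbon, a lone CH bonded only to C3 of the oxolane (ring A), to C1 of the syringyl arene (ring C) and to oxygen. The key step inserts this carbon from dichloromethane between C3 and a boron atom and then moves the aryl group from boron onto it. One flask thus delivers the whole skeleton and the carbinol configuration, with boron left as a masked hydroxyl. The precursor is the trans-4-(arylmethyl)oxolan-3-yl boronic ester of (S,S)-1,2-dicyclohexylethane-1,2-diol, reached by ring-closing metathesis and asymmetric hydroboration.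

Key step: step 8

Assumption (remark on the chemistry): the facial sense of monoisopinocampheylborane (IpcBH2) toward dihydrofuran 9 is taken to be that established for 1-alkylcyclopentenes, on which basis the reagent derived from (−)-α-pinene is chosen for the (3S,4S) borane; should the sense prove opposite, the reagent from (+)-α-pinene is used in the same way.

Step 1
Reactants: 1 4-bromo-2-methoxyphenol
Product: 2 benzyl 4-bromo-2-methoxyphenyl ether
Conditions: BnBr (1.1 equiv), K2CO3 (1.5 equiv), DMF, rt
Reagents that add atoms: benzyl bromide, BrCc1ccccc1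
Why: Williamson etherification of the phenoxide with a reactive benzylic bromide is reliable, and the benzyl ether is chosen because it is inert to magnesium, organolithium, borane and peroxide chemistry and leaves at the end under neutral hydrogenolysis.

Step 2
Reactants: 2 benzyl 4-bromo-2-methoxyphenyl ether; 3 3-chloro-2-(chloromethyl)prop-1-ene
Product: 5 benzyl 4-[2-(chloromethyl)prop-2-en-1-yl]-2-methoxyphenyl ether, via arylmagnesium bromide 4 (not isolated)
Conditions: Mg, I2 (cat.), THF, 50 °C; then added to 3 (3 equiv), CuI (5 mol %), THF, −20 °C → rt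
Reagents that add atoms: none
Why: Magnesium insertion into the aryl bromide followed by copper-catalysed allylic substitution of one chloride of the symmetrical dichloride, whose SN2 and SN2' pathways converge on the same product, should give the mono-arylated allylic chloride, the excess of 3 suppressing double substitution.

Step 3
Reactants: 5 benzyl 4-[2-(chloromethyl)prop-2-en-1-yl]-2-methoxyphenyl ether; 6 prop-2-en-1-ol
Product: 8 benzyl 2-methoxy-4-{2-[(prop-2-en-1-yloxy)methyl]prop-2-en-1-yl}phenyl ether, via sodium prop-2-en-1-olate 7 (not isolated)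
Conditions: 6 (1.5 equiv), NaH, THF, 0 °C; then 5, Bu4NI (10 mol %), rt → 50 °C
Reagents that add atoms: none
Why: Williamson ether synthesis between a primary alkoxide and a primary allylic chloride, helped by iodide exchange, should be clean because direct and allylic-transposed substitution again give one and the same ether.

Step 4
Reactants: 8 benzyl 2-methoxy-4-{2-[(prop-2-en-1-yloxy)methyl]prop-2-en-1-yl}phenyl ether
Product: 9 3-[4-(benzyloxy)-3-methoxybenzyl]-2,5-dihydrofuran
Conditions: second-generation Grubbs catalyst (2 mol %), 1,4-benzoquinone (10 mol %), CH2Cl2 (0.05 M), 40 °C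
Reagents that add atoms: none
Why: Ring-closing olefin metathesis between the allyl and the 2-substituted allyl terminus closes the unstrained five-membered ring with loss of ethene, the second-generation catalyst being active enough for a trisubstituted alkene and benzoquinone holding back ruthenium hydride isomerisation to the enol ether.

Step 5
Reactants: 9 3-[4-(benzyloxy)-3-methoxybenzyl]-2,5-dihydrofuran; 10 (1S,2S)-1,2-dicyclohexylethane-1,2-diol
Product: 13 (4S,5S)-2-{(3S,4S)-4-[4-(benzyloxy)-3-methoxybenzyl]oxolan-3-yl}-4,5-dicyclohexyl-1,3,2-dioxaborolane, via isopinocampheyl oxolanyl borane 11 (not isolated), via diethyl boronate 12 (not isolated)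
Conditions: IpcBH2 from (−)-α-pinene (1.1 equiv; freshly liberated from its TMEDA adduct with BF3·OEt2 and filtered), Et2O, −25 °C, 24 h; CH3CHO (excess), 0 °C → rt; 10 (1.0 equiv), Et2O, rt; crystallisation or chromatography
Reagents that add atoms: monoisopinocampheylborane derived from (−)-α-pinene, B[C@H]1C[C@H]2C[C@@H]([C@@H]1C)C2(C)C
Why: Asymmetric hydroboration adds H and B syn across the trisubstituted alkene with boron at the unsubstituted carbon, so boron ends trans to the arylmethyl group and both ring stereocentres (3S,4S) are set together by the reagent's choice of alkene face; acetaldehyde then expels α-pinene to leave the diethyl boronate, diol exchange gives the robust cyclic ester, and any (3R,4R) material is from this point a diastereomer that crystallisation or chromatography should remove.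

Step 6
Reactants: 14 4-bromo-2,6-dimethoxyphenol
Product: 15 benzyl 4-bromo-2,6-dimethoxyphenyl ether
Conditions: BnBr (1.2 equiv), K2CO3 (2 equiv), DMF, 60 °C
Reagents that add atoms: benzyl bromide, BrCc1ccccc1
Why: Williamson etherification of the flanked but still nucleophilic phenoxide with benzyl bromide should proceed on gentle warming, giving the same protecting group as on the other arene so that one final operation removes both.

Step 7
Reactants: 15 benzyl 4-bromo-2,6-dimethoxyphenyl ether
Product: 16 [4-(benzyloxy)-3,5-dimethoxyphenyl]magnesium bromide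
Conditions: Mg turnings, I2 (cat.), THF, 50 °C; kept as a titrated THF solution
Reagents that add atoms: magnesium, [Mg]
Why: Grignard formation by insertion of magnesium into the aryl bromide tolerates the methyl and benzyl ethers, and titration allows the excess required in step 8 to be dosed.

Step 8
Reactants: 13 (4S,5S)-2-{(3S,4S)-4-[4-(benzyloxy)-3-methoxybenzyl]oxolan-3-yl}-4,5-dicyclohexyl-1,3,2-dioxaborolane; 17 dichloromethane; 16 [4-(benzyloxy)-3,5-dimethoxyphenyl]magnesium bromide
Product: 22 (4S,5S)-2-[(S)-[4-(benzyloxy)-3,5-dimethoxyphenyl]{(3S,4S)-4-[4-(benzyloxy)-3-methoxybenzyl]oxolan-3-yl}methyl]-4,5-dicyclohexyl-1,3,2-dioxaborolane, via (dichloromethyl)lithium 18 (not isolated), via lithium dichloromethyl borate 19 (not isolated), via alpha-chloro boronic ester 20 (not isolated), via bromomagnesium aryl borate 21 (not isolated)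
Conditions: 17 (1.7 equiv), n-BuLi (1.3 equiv), THF, −100 °C; 13, −100 °C; ZnCl2 (1.0 equiv, THF), −100 °C → rt, 4 h; then −78 °C, 16 (3.5 equiv), → rt, 16 h; aq. NH4Cl
Reagents that add atoms: none
Why: (Dichloromethyl)lithium 18 adds to boron of 13 to give ate complex 19, in which ZnCl2 bridges one dioxaborolane oxygen and one chloride so that oxolane C3 migrates from boron to carbon with retention and loss of that chloride, giving 20; Grignard reagent 16 then forms ate complex 21, whose aryl group migrates anti to the remaining chloride with inversion to give 22. The closest known reaction type is the Matteson homologation of chiral diol boronic esters with (dichloromethyl)lithium and ZnCl2 followed by Grignard displacement of the α-chloride, applied here to a secondary alkyl boronic ester. No ring is closed. The one new stereocentre, the future carbinol carbon, is controlled by the (S,S)-diol on boron, which by the established sense of this reaction gives the (R)-chloride and, after the invertive aryl transfer, the (S)-configured benzylic boronic ester, while the ring stereocentres are not touched. The step needs discrimination between the two diastereotopic chlorides, which the C2-symmetric dioxaborolane secures through the zinc chelate, and it needs 1,2-migration to outrun ring-opening loss of the oxolane oxygen beta to boron, which the low temperature and the imperfect anti alignment of C3–B and C2–O imposed by the five-membered ring should ensure.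

Step 9
Reactants: 22 (4S,5S)-2-[(S)-[4-(benzyloxy)-3,5-dimethoxyphenyl]{(3S,4S)-4-[4-(benzyloxy)-3-methoxybenzyl]oxolan-3-yl}methyl]-4,5-dicyclohexyl-1,3,2-dioxaborolane
Product: 23 (S)-[4-(benzyloxy)-3,5-dimethoxyphenyl]{(3S,4S)-4-[4-(benzyloxy)-3-methoxybenzyl]oxolan-3-yl}methanol
Conditions: H2O2 (30 % aq.), NaOH (2 M aq.), THF, 0 °C → rt
Reagents that add atoms: hydrogen peroxide, OO
Why: Oxidation of the boronic ester proceeds by addition of hydroperoxide to boron and migration of the benzylic carbon from boron to oxygen with retention, so the (S) configuration set in step 8 is carried into the carbinol while the benzyl ethers stay untouched and diol 10 is recovered.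

Step 10
Reactants: 23 (S)-[4-(benzyloxy)-3,5-dimethoxyphenyl]{(3S,4S)-4-[4-(benzyloxy)-3-methoxybenzyl]oxolan-3-yl}methanol
Product: 24 4-[(S)-hydroxy{(3S,4S)-4-[(4-hydroxy-3-methoxyphenyl)methyl]oxolan-3-yl}methyl]-2,6-dimethoxyphenol
Conditions: H2 (1 atm), 10 % Pd/C, EtOAc, rt, stopped when debenzylation is complete
Reagents that add atoms: none
Why: Catalytic hydrogenolysis should cleave the two aryl benzyl ethers under neutral conditions much faster than the secondary benzylic C–O bond, and no stereocentre takes part.

Compound list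

1 | 4-bromo-2-methoxyphenol | COc1cc(Br)ccc1O | starting material
2 | benzyl 4-bromo-2-methoxyphenyl ether | COc1cc(Br)ccc1OCc1ccccc1 | intermediate
3 | 3-chloro-2-(chloromethyl)prop-1-ene | C=C(CCl)CCl | starting material
4 | [4-(benzyloxy)-3-methoxyphenyl]magnesium bromide | COc1cc([Mg]Br)ccc1OCc1ccccc1 | intermediate
5 | benzyl 4-[2-(chloromethyl)prop-2-en-1-yl]-2-methoxyphenyl ether | COc1cc(CC(=C)CCl)ccc1OCc1ccccc1 | intermediate
6 | prop-2-en-1-ol | C=CCO | starting material
7 | sodium prop-2-en-1-olate | [Na+].[O-]CC=C | intermediate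
8 | benzyl 2-methoxy-4-{2-[(prop-2-en-1-yloxy)methyl]prop-2-en-1-yl}phenyl ether | COc1cc(CC(=C)COCC=C)ccc1OCc1ccccc1 | intermediate
9 | 3-[4-(benzyloxy)-3-methoxybenzyl]-2,5-dihydrofuran | COc1cc(CC2=CCOC2)ccc1OCc1ccccc1 | intermediate
10 | (1S,2S)-1,2-dicyclohexylethane-1,2-diol | O[C@@H](C1CCCCC1)[C@@H](O)C1CCCCC1 | starting material
11 | {(3S,4S)-4-[4-(benzyloxy)-3-methoxybenzyl]oxolan-3-yl}(isopinocampheyl)borane (isopinocampheyl group from (−)-α-pinene; monomer drawn) | COc1cc(C[C@@H]2COC[C@H]2B[C@H]2C[C@H]3C[C@@H]([C@@H]2C)C3(C)C)ccc1OCc1ccccc1 | intermediate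
12 | diethyl {(3S,4S)-4-[4-(benzyloxy)-3-methoxybenzyl]oxolan-3-yl}boronate | COc1cc(C[C@@H]2COC[C@H]2B(OCC)OCC)ccc1OCc1ccccc1 | intermediate
13 | (4S,5S)-2-{(3S,4S)-4-[4-(benzyloxy)-3-methoxybenzyl]oxolan-3-yl}-4,5-dicyclohexyl-1,3,2-dioxaborolane | COc1cc(C[C@@H]2COC[C@H]2B3O[C@@H](C4CCCCC4)[C@H](C4CCCCC4)O3)ccc1OCc1ccccc1 | intermediate
14 | 4-bromo-2,6-dimethoxyphenol | COc1cc(Br)cc(OC)c1O | starting material
15 | benzyl 4-bromo-2,6-dimethoxyphenyl ether | COc1cc(Br)cc(OC)c1OCc1ccccc1 | intermediate
16 | [4-(benzyloxy)-3,5-dimethoxyphenyl]magnesium bromide | COc1cc([Mg]Br)cc(OC)c1OCc1ccccc1 | intermediate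
17 | dichloromethane | ClCCl | starting material
18 | (dichloromethyl)lithium | [Li]C(Cl)Cl | intermediate
19 | lithium (dichloromethyl){(3S,4S)-4-[4-(benzyloxy)-3-methoxybenzyl]oxolan-3-yl}[(1S,2S)-1,2-dicyclohexylethane-1,2-diolato]borate | [Li+].COc1cc(C[C@@H]2COC[C@H]2[B-]3(C(Cl)Cl)O[C@@H](C4CCCCC4)[C@H](C4CCCCC4)O3)ccc1OCc1ccccc1 | intermediate
20 | (4S,5S)-2-[(R)-chloro{(3S,4S)-4-[4-(benzyloxy)-3-methoxybenzyl]oxolan-3-yl}methyl]-4,5-dicyclohexyl-1,3,2-dioxaborolane | COc1cc(C[C@@H]2COC[C@H]2[C@H](Cl)B3O[C@@H](C4CCCCC4)[C@H](C4CCCCC4)O3)ccc1OCc1ccccc1 | intermediate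
21 | bromomagnesium [4-(benzyloxy)-3,5-dimethoxyphenyl][(R)-chloro{(3S,4S)-4-[4-(benzyloxy)-3-methoxybenzyl]oxolan-3-yl}methyl][(1S,2S)-1,2-dicyclohexylethane-1,2-diolato]borate | [Mg+]Br.COc1cc(C[C@@H]2COC[C@H]2[C@H](Cl)[B-]3(c4cc(OC)c(OCc5ccccc5)c(OC)c4)O[C@@H](C4CCCCC4)[C@H](C4CCCCC4)O3)ccc1OCc1ccccc1 | intermediate
22 | (4S,5S)-2-[(S)-[4-(benzyloxy)-3,5-dimethoxyphenyl]{(3S,4S)-4-[4-(benzyloxy)-3-methoxybenzyl]oxolan-3-yl}methyl]-4,5-dicyclohexyl-1,3,2-dioxaborolane | COc1cc(C[C@@H]2COC[C@H]2[C@H](B3O[C@@H](C4CCCCC4)[C@H](C4CCCCC4)O3)c2cc(OC)c(OCc3ccccc3)c(OC)c2)ccc1OCc1ccccc1 | intermediate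
23 | (S)-[4-(benzyloxy)-3,5-dimethoxyphenyl]{(3S,4S)-4-[4-(benzyloxy)-3-methoxybenzyl]oxolan-3-yl}methanol | COc1cc(C[C@@H]2COC[C@H]2[C@H](O)c2cc(OC)c(OCc3ccccc3)c(OC)c2)ccc1OCc1ccccc1 | intermediate
24 | 4-[(S)-hydroxy{(3S,4S)-4-[(4-hydroxy-3-methoxyphenyl)methyl]oxolan-3-yl}methyl]-2,6-dimethoxyphenol | COc1cc(C[C@@H]2COC[C@H]2[C@H](O)c2cc(OC)c(O)c(OC)c2)ccc1O | target

Total step count: 10. Longest linear sequence: 8 steps (steps 1 to 5, then 8, 9 and 10, from 1 to 24); steps 6 and 7 form the short branch that supplies 16.

Steps most likely to fail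

Step 8. What may go wrong is slow transfer of the aryl group at the hindered α-chloro centre, with chloride-induced epimerisation of the α-chloro ester in the meantime, so that aryl transfer is incomplete or stereochemically leaky. The fallback sets out from 20, isolated after the first half of the step, and comes back to the route at 23. It replaces the second 1,2-shift by carbonyl chemistry.
- Buffered oxidation of 20 (NaBO3·4H2O, THF/water, rt) should give the aldehyde (3S,4S)-4-[4-(benzyloxy)-3-methoxybenzyl]oxolane-3-carbaldehyde F1.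
- Addition of 16 (THF, −78 °C) should give 23 mixed with its carbinol epimer (R)-[4-(benzyloxy)-3,5-dimethoxyphenyl]{(3S,4S)-4-[4-(benzyloxy)-3-methoxybenzyl]oxolan-3-yl}methanol F2.
- Oxidation of the mixture with Dess–Martin periodinane (CH2Cl2, rt) converges on the ketone {(3S,4S)-4-[4-(benzyloxy)-3-methoxybenzyl]oxolan-3-yl}[4-(benzyloxy)-3,5-dimethoxyphenyl]methanone F3.
- CBS reduction of F3 with (R)-1-methyl-3,3-diphenyltetrahydro-1H,3H-pyrrolo[1,2-c][1,3,2]oxazaborole (10 mol %) and BH3·SMe2 (THF, −20 °C), with the aryl group as the large substituent, should deliver 23.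

Step 5. What may go wrong is poor facial selectivity of the chiral borane toward an alkene whose two faces differ only through a flexible arylmethyl group, which would carry the (3R,4R) series forward. The fallback sets out from 9 and comes back at 13, and shifts the stereochemical task from induction to resolution by the auxiliary that the key step needs in any case.
- Uncatalysed hydroboration with catecholborane (neat, 100 °C) should give the racemic trans boronate (3RS,4RS)-2-{4-[4-(benzyloxy)-3-methoxybenzyl]oxolan-3-yl}-1,3,2-benzodioxaborole F4.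
- Exchange with 10 (Et2O, rt) releases catechol and gives 13 together with its ring-antipodal diastereomer (4S,5S)-2-{(3R,4R)-4-[4-(benzyloxy)-3-methoxybenzyl]oxolan-3-yl}-4,5-dicyclohexyl-1,3,2-dioxaborolane F5.
- Because these two esters are diastereomers, they are separated by fractional crystallisation or chromatography.

Step 10. What may go wrong is over-reduction, that is hydrogenolytic loss of the electron-rich benzylic hydroxyl while the benzyl ethers are being removed. The fallback sets out from 22 and comes back at 24, and reverses the order of the last two operations so that no benzylic C–O bond is present during hydrogenation.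
- H2 over 10 % Pd/C in EtOAc should convert 22 into the diphenol boronic ester 4-[(S)-[(4S,5S)-4,5-dicyclohexyl-1,3,2-dioxaborolan-2-yl]{(3S,4S)-4-(4-hydroxy-3-methoxybenzyl)oxolan-3-yl}methyl]-2,6-dimethoxyphenol F6, the benzylic C–B bond being inert to these conditions.
- Mild oxidation with NaBO3·4H2O in THF/water at rt should then give 24 with retention.

Further compounds

F1 | step 8 | (3S,4S)-4-[4-(benzyloxy)-3-methoxybenzyl]oxolane-3-carbaldehyde | COc1cc(C[C@@H]2COC[C@H]2C=O)ccc1OCc1ccccc1
F2 | step 8 | (R)-[4-(benzyloxy)-3,5-dimethoxyphenyl]{(3S,4S)-4-[4-(benzyloxy)-3-methoxybenzyl]oxolan-3-yl}methanol | COc1cc(C[C@@H]2COC[C@H]2[C@@H](O)c2cc(OC)c(OCc3ccccc3)c(OC)c2)ccc1OCc1ccccc1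
F3 | step 8 | {(3S,4S)-4-[4-(benzyloxy)-3-methoxybenzyl]oxolan-3-yl}[4-(benzyloxy)-3,5-dimethoxyphenyl]methanone | COc1cc(C[C@@H]2COC[C@H]2C(=O)c2cc(OC)c(OCc3ccccc3)c(OC)c2)ccc1OCc1ccccc1
F4 | step 5 | (3RS,4RS)-2-{4-[4-(benzyloxy)-3-methoxybenzyl]oxolan-3-yl}-1,3,2-benzodioxaborole (racemic trans; the 3S,4S enantiomer is drawn) | COc1cc(C[C@@H]2COC[C@H]2B3Oc4ccccc4O3)ccc1OCc1ccccc1
F5 | step 5 | (4S,5S)-2-{(3R,4R)-4-[4-(benzyloxy)-3-methoxybenzyl]oxolan-3-yl}-4,5-dicyclohexyl-1,3,2-dioxaborolane | COc1cc(C[C@H]2COC[C@@H]2B3O[C@@H](C4CCCCC4)[C@H](C4CCCCC4)O3)ccc1OCc1ccccc1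
F6 | step 10 | 4-[(S)-[(4S,5S)-4,5-dicyclohexyl-1,3,2-dioxaborolan-2-yl]{(3S,4S)-4-(4-hydroxy-3-methoxybenzyl)oxolan-3-yl}methyl]-2,6-dimethoxyphenol | COc1cc(C[C@@H]2COC[C@H]2[C@H](B3O[C@@H](C4CCCCC4)[C@H](C4CCCCC4)O3)c2cc(OC)c(O)c(OC)c2)ccc1O
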